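**Retrosynthetic overview**

Labels: C1 (bridgehead CH), C2 (guaiacyl CH), O3, C4H2, C5 (C–OH), C6 (syringyl CH), O7, C8H2; ring A = C1–C2–O3–C4–C5, ring B = C5–C6–O7–C8–C1.
Feature: C1 is bonded to C2, C5 and C8, C5 carries oxygen and C6 an aryl group, so ring B is the four-membered ketone C1–C5–C6–C8 with O7 inserted between C6 and C8, i.e. a ketene (C8=C1) added across an aryl ketone enol ether (C5=C6).
Disconnections: C8 carbonyl to CH2 and O7 out (lactone reduction, Baeyer–Villiger), then C1–C5 and C8–C6 ([2+2]), then C1–C2 (Wolff shift), giving the diazoketone of an O-alkylated (R)-vanillylmandelic acid.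
That acid comes from O3–C2 bond formation by enantioselective carbenoid O–H insertion of a guaiacyl diazoacetate into a syringyl hydroxymethyl ketone, followed by Z enol silylation.
Ring order: ring A and the four-membered ring together in step 9, ring B by oxygen insertion in step 10.

Key step: step 9

Remark: the phenols are carried as TIPS ethers and the C5 oxygen as a TBS ether. The carbenoid is placed on the guaiacyl side because an arylmethyl diazoketone carbenoid on the syringyl side would attack its own electron-rich ring. The ligand enantiomer that gives the (R)-ether in step 5 is to be fixed by a small test run.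

**Route**

Step 1
Reactants: 1 methyl homovanillate
Product: 2 methyl [3-methoxy-4-(triisopropylsilyloxy)phenyl]acetate
Conditions: TIPSCl, imidazole, DMF, 20 °C
Reagents that add atoms: chlorotriisopropylsilane CC(C)[Si](Cl)(C(C)C)C(C)C
Why: Phenol silylation (silyl ether formation); the TIPS ether should survive DBU, tin hydroxide and cold Lewis acid and fall to fluoride at the end.

Step 2
Reactants: 2 methyl [3-methoxy-4-(triisopropylsilyloxy)phenyl]acetate
Product: 3 methyl diazo[3-methoxy-4-(triisopropylsilyloxy)phenyl]acetate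
Conditions: 4-acetamidobenzenesulfonyl azide, DBU, MeCN, 0 → 20 °C
Reagents that add atoms: 4-acetamidobenzenesulfonyl azide CC(=O)Nc1ccc(cc1)S(=O)(=O)N=[N+]=[N-]
Why: Regitz diazo transfer to the benzylic ester position should give the donor–acceptor diazo ester; no stereocenter is involved.

Step 3
Reactants: 4 homosyringic acid
Product: 6 [3,5-dimethoxy-4-(triisopropylsilyloxy)phenyl]acetic acid, via bis-silylated TIPS ester 5 (not isolated)
Conditions: TIPSCl (2.4 equiv), imidazole, DMF, 40 °C; then K2CO3, MeOH/THF/H2O, 20 °C; dilute HCl work-up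
Reagents that add atoms: chlorotriisopropylsilane CC(C)[Si](Cl)(C(C)C)C(C)C
Why: Silylation of phenol and acid followed by selective hydrolysis of the labile silyl ester, the hindered aryl TIPS ether being stable to carbonate in aqueous methanol.

Step 4
Reactants: 6 [3,5-dimethoxy-4-(triisopropylsilyloxy)phenyl]acetic acid
Product: 9 1-[3,5-dimethoxy-4-(triisopropylsilyloxy)phenyl]-3-hydroxypropan-2-one, via acid chloride 7 (not isolated), via silylated keto ester adduct 8 (not isolated)
Conditions: (COCl)2, DMF (cat.), CH2Cl2, 0 → 20 °C, concentrate; tris(trimethylsilyloxy)ethylene, neat, 95 °C; then 0.6 M HCl, dioxane, 80 °C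
Reagents that add atoms: tris(trimethylsilyloxy)ethylene C[Si](C)(C)OC=C(O[Si](C)(C)C)O[Si](C)(C)C
Why: Acid chloride formation, C-acylation of the ketene tris(silyl) acetal and acidic hydrolysis with decarboxylation (hydroxymethyl ketone synthesis from acid chlorides) should give the primary α-hydroxy ketone, the aryl TIPS ether tolerating the dilute acid.

Step 5
Reactants: 3 methyl diazo[3-methoxy-4-(triisopropylsilyloxy)phenyl]acetate; 9 1-[3,5-dimethoxy-4-(triisopropylsilyloxy)phenyl]-3-hydroxypropan-2-one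
Product: 10 methyl (2R)-2-{3-[3,5-dimethoxy-4-(triisopropylsilyloxy)phenyl]-2-oxopropoxy}-2-[3-methoxy-4-(triisopropylsilyloxy)phenyl]acetate
Conditions: FeCl2·4H2O (5 mol%), single-enantiomer spiro-bisoxazoline ligand 7,7'-bis(4-phenyl-4,5-dihydrooxazol-2-yl)-1,1'-spirobiindane (6 mol%), NaB[3,5-(CF3)2C6H3]4 (6 mol%), CHCl3, 40 °C, slow addition of 3
Reagents that add atoms: none
Why: Enantioselective carbenoid O–H insertion: the donor–acceptor carbenoid of divalent iron is attacked by the primary hydroxyl of 9 and the metal-bound ylide is protonated inside the chiral pocket, which forms O3–C2 and sets C2 as R, this carbenoid having no intramolecular outlet.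

Step 6
Reactants: 10 methyl (2R)-keto ester
Product: 11 (2R)-2-{3-[3,5-dimethoxy-4-(triisopropylsilyloxy)phenyl]-2-oxopropoxy}-2-[3-methoxy-4-(triisopropylsilyloxy)phenyl]acetic acid
Conditions: Me3SnOH (4 equiv), ClCH2CH2Cl, 70 °C; 0.5 M HCl wash
Reagents that add atoms: trimethyltin hydroxide C[Sn](C)(C)O
Why: Mild ester hydrolysis by trimethyltin hydroxide avoids the hydroxide-induced enolisation that could epimerise C2 or start a Claisen-type closure of the benzyl ketone onto the ester.

Step 7
Reactants: 11 (2R)-keto acid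
Product: 13 (2R)-2-{[(2Z)-2-(tert-butyldimethylsilyloxy)-3-[3,5-dimethoxy-4-(triisopropylsilyloxy)phenyl]prop-2-en-1-yl]oxy}-2-[3-methoxy-4-(triisopropylsilyloxy)phenyl]acetic acid, via silyl ester 12 (not isolated)
Conditions: TBSOTf (2.4 equiv), Et3N (4 equiv), CH2Cl2, −78 → 0 °C; then MeOH/H2O, 0 → 20 °C; pH 6 phosphate buffer work-up, used at once
Reagents that add atoms: tert-butyldimethylsilyl triflate CC(C)(C)[Si](C)(C)OS(=O)(=O)C(F)(F)F
Why: Soft enolisation (silyl triflate and amine) of the benzyl ketone should give the conjugated silyl enol ether toward C6 as the Z isomer (aryl cis to the silyloxy group, as expected for aryl acetone enol ethers), the acid being silylated in passing and the silyl ester then cleaved by aqueous methanol.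

Step 8
Reactants: 13 Z silyl enol ether acid
Product: 15 (3R)-3-{[(2Z)-2-(tert-butyldimethylsilyloxy)-3-[3,5-dimethoxy-4-(triisopropylsilyloxy)phenyl]prop-2-en-1-yl]oxy}-1-diazo-3-[3-methoxy-4-(triisopropylsilyloxy)phenyl]propan-2-one, via mixed anhydride 14 (not isolated)
Conditions: i-BuOCOCl, N-methylmorpholine, THF, −20 °C; then TMSCHN2 (2 M in hexanes), MeCN, 0 → 20 °C
Reagents that add atoms: (trimethylsilyl)diazomethane C[Si](C)(C)C=[N+]=[N-]
Why: Mixed carbonic anhydride activation under a weak base in the cold and acylation of the diazoalkane (diazoketone synthesis of the Arndt–Eistert type) should leave the enol ether and the configuration at C2 untouched.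

Step 9
Reactants: 15 diazoketone
Product: 17 (1R,2S,5S,6R)-cyclobutanone: cis-fused 3-oxabicyclo[3.2.0]heptanone (ring A plus C1–C5–C6–C8 with C8=O) carrying 3-methoxy-4-(triisopropylsilyloxy)phenyl at C2 (exo); tert-butyldimethylsilyloxy at C5; 3,5-dimethoxy-4-(triisopropylsilyloxy)phenyl at C6 (cis to the C5 oxygen), via ketene 16 (not isolated)
Conditions: hν (365 nm), PhMe (0.005 M, degassed, dry), 20 °C; then 60 °C in the dark until the ketene is consumed
Reagents that add atoms: none
Why: Light at 365 nm excites only the diazoketone, which loses N2 with a concerted 1,2-shift of C2 (retention) to give ketene 16 (O=C8=C1H–C2, C1–C2 formed); this is a photochemical Wolff rearrangement followed by an intramolecular ketene–alkene [2+2] cycloaddition, the closest known types being the closure of tethered ketenes onto alkenes to bicyclo[3.2.0]heptanones and the addition of ketenes to silyl enol ethers to 3-silyloxycyclobutanones. The cycloaddition is concerted but asynchronous: electrophilic C8 bonds to the nucleophilic enol ether carbon C6 while C1 bonds to the oxocarbenium-like C5, so ring A closes as a five-membered ring in a 5-exo sense on C5=C6 and the four-membered ketone closes in the same event. C1 and C5 are set cis by the three-atom tether, C6 is set relative to C5 by suprafacial addition to the Z alkene (syringyl cis to the silyloxy group), and the absolute sense of all three follows from C2, whose guaiacyl group takes the exo position away from the forming cyclobutanone. The step needs regioselectivity (fused, not bridged), secured by the polarity of the enol ether and the tether length; face selectivity, secured by the C2 substituent; and retention of the Z geometry, secured by a wavelength the styrenyl enol ether does not absorb and by high dilution, which also suppresses ketene dimerisation.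

Step 10
Reactants: 17 cyclobutanone
Product: 18 (1R,2S,5S,6R)-5-(tert-butyldimethylsilyloxy)-6-[3,5-dimethoxy-4-(triisopropylsilyloxy)phenyl]-2-[3-methoxy-4-(triisopropylsilyloxy)phenyl]-3,7-dioxabicyclo[3.3.0]octan-8-one
Conditions: mCPBA, NaHCO3, CH2Cl2, 0 °C
Reagents that add atoms: 3-chloroperoxybenzoic acid OOC(=O)c1cccc(Cl)c1
Why: Baeyer–Villiger oxidation driven by cyclobutanone strain: in the Criegee adduct the benzylic C6, bearing the electron-rich aryl group and only one β-oxygen, should migrate in preference to C1 and with retention, placing O7 between C6 and C8.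

Step 11
Reactants: 18 lactone
Product: 19 (1R,2S,5S,6R)-5-(tert-butyldimethylsilyloxy)-6-[3,5-dimethoxy-4-(triisopropylsilyloxy)phenyl]-2-[3-methoxy-4-(triisopropylsilyloxy)phenyl]-3,7-dioxabicyclo[3.3.0]octan-8-ol (lactol; both C8 epimers)
Conditions: i-Bu2AlH, CH2Cl2, −78 °C; aq. KNaC4H4O6 (potassium sodium tartrate)
Reagents that add atoms: none
Why: Partial reduction of the γ-lactone to the lactol (aluminium hydride reduction), the tetrahedral aluminium acetal being stable at −78 °C so that over-reduction and β-elimination of the C5 silyloxy group are avoided.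

Step 12
Reactants: 19 lactol
Product: 20 (1R,2S,5S,6R)-5-(tert-butyldimethylsilyloxy)-6-[3,5-dimethoxy-4-(triisopropylsilyloxy)phenyl]-2-[3-methoxy-4-(triisopropylsilyloxy)phenyl]-3,7-dioxabicyclo[3.3.0]octane
Conditions: Et3SiH, BF3·OEt2, CH2Cl2, −78 → −40 °C
Reagents that add atoms: none
Why: Ionic hydrogenation of the lactol: BF3 ionises the hemiacetal to the C8 oxocarbenium ion, which the silane reduces to the C8 methylene, no stereocenter arising at C8 and the low temperature protecting the benzylic ethers and silyl groups.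

Step 13
Reactants: 20 tris-silyl ether
Product: 21 fraxiresinol
Conditions: Bu4NF, AcOH, THF, 0 → 20 °C
Reagents that add atoms: none
Why: Fluoride cleavage of the two aryl TIPS ethers and the tertiary TBS ether (desilylation), acetic acid buffering keeping phenoxide-driven opening of the benzylic ethers from epimerising C2 or C6.

**Compound list**

1 | methyl homovanillate | COC(=O)Cc1ccc(O)c(OC)c1 | starting material
2 | methyl [3-methoxy-4-(triisopropylsilyloxy)phenyl]acetate | COC(=O)Cc1ccc(O[Si](C(C)C)(C(C)C)C(C)C)c(OC)c1 | intermediate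
3 | methyl diazo[3-methoxy-4-(triisopropylsilyloxy)phenyl]acetate | COC(=O)C(=[N+]=[N-])c1ccc(O[Si](C(C)C)(C(C)C)C(C)C)c(OC)c1 | intermediate
4 | homosyringic acid | COc1cc(CC(=O)O)cc(OC)c1O | starting material
5 | triisopropylsilyl [3,5-dimethoxy-4-(triisopropylsilyloxy)phenyl]acetate | COc1cc(CC(=O)O[Si](C(C)C)(C(C)C)C(C)C)cc(OC)c1O[Si](C(C)C)(C(C)C)C(C)C | intermediate (not isolated)
6 | [3,5-dimethoxy-4-(triisopropylsilyloxy)phenyl]acetic acid | COc1cc(CC(=O)O)cc(OC)c1O[Si](C(C)C)(C(C)C)C(C)C | intermediate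
7 | [3,5-dimethoxy-4-(triisopropylsilyloxy)phenyl]acetyl chloride | COc1cc(CC(=O)Cl)cc(OC)c1O[Si](C(C)C)(C(C)C)C(C)C | intermediate (not isolated)
8 | trimethylsilyl 4-[3,5-dimethoxy-4-(triisopropylsilyloxy)phenyl]-3-oxo-2-(trimethylsilyloxy)butanoate | COc1cc(CC(=O)C(O[Si](C)(C)C)C(=O)O[Si](C)(C)C)cc(OC)c1O[Si](C(C)C)(C(C)C)C(C)C | intermediate (not isolated)
9 | 1-[3,5-dimethoxy-4-(triisopropylsilyloxy)phenyl]-3-hydroxypropan-2-one | COc1cc(CC(=O)CO)cc(OC)c1O[Si](C(C)C)(C(C)C)C(C)C | intermediate
10 | methyl (2R)-2-{3-[3,5-dimethoxy-4-(triisopropylsilyloxy)phenyl]-2-oxopropoxy}-2-[3-methoxy-4-(triisopropylsilyloxy)phenyl]acetate | COc1cc([C@@H](OCC(=O)Cc2cc(OC)c(O[Si](C(C)C)(C(C)C)C(C)C)c(OC)c2)C(=O)OC)ccc1O[Si](C(C)C)(C(C)C)C(C)C | intermediate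
11 | (2R)-2-{3-[3,5-dimethoxy-4-(triisopropylsilyloxy)phenyl]-2-oxopropoxy}-2-[3-methoxy-4-(triisopropylsilyloxy)phenyl]acetic acid | COc1cc([C@@H](OCC(=O)Cc2cc(OC)c(O[Si](C(C)C)(C(C)C)C(C)C)c(OC)c2)C(=O)O)ccc1O[Si](C(C)C)(C(C)C)C(C)C | intermediate
12 | tert-butyldimethylsilyl ester of acid 13 (Z silyl enol ether, 2R) | COc1cc([C@@H](OC/C(O[Si](C)(C)C(C)(C)C)=C/c2cc(OC)c(O[Si](C(C)C)(C(C)C)C(C)C)c(OC)c2)C(=O)O[Si](C)(C)C(C)(C)C)ccc1O[Si](C(C)C)(C(C)C)C(C)C | intermediate (not isolated)
13 | (2R)-2-{[(2Z)-2-(tert-butyldimethylsilyloxy)-3-[3,5-dimethoxy-4-(triisopropylsilyloxy)phenyl]prop-2-en-1-yl]oxy}-2-[3-methoxy-4-(triisopropylsilyloxy)phenyl]acetic acid | COc1cc([C@@H](OC/C(O[Si](C)(C)C(C)(C)C)=C/c2cc(OC)c(O[Si](C(C)C)(C(C)C)C(C)C)c(OC)c2)C(=O)O)ccc1O[Si](C(C)C)(C(C)C)C(C)C | intermediate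
14 | isobutyl carbonic mixed anhydride of acid 13 | COc1cc([C@@H](OC/C(O[Si](C)(C)C(C)(C)C)=C/c2cc(OC)c(O[Si](C(C)C)(C(C)C)C(C)C)c(OC)c2)C(=O)OC(=O)OCC(C)C)ccc1O[Si](C(C)C)(C(C)C)C(C)C | intermediate (not isolated)
15 | (3R)-3-{[(2Z)-2-(tert-butyldimethylsilyloxy)-3-[3,5-dimethoxy-4-(triisopropylsilyloxy)phenyl]prop-2-en-1-yl]oxy}-1-diazo-3-[3-methoxy-4-(triisopropylsilyloxy)phenyl]propan-2-one | COc1cc([C@@H](OC/C(O[Si](C)(C)C(C)(C)C)=C/c2cc(OC)c(O[Si](C(C)C)(C(C)C)C(C)C)c(OC)c2)C(=O)C=[N+]=[N-])ccc1O[Si](C(C)C)(C(C)C)C(C)C | intermediate (key-step precursor)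
16 | (3S)-3-{[(2Z)-2-(tert-butyldimethylsilyloxy)-3-[3,5-dimethoxy-4-(triisopropylsilyloxy)phenyl]prop-2-en-1-yl]oxy}-3-[3-methoxy-4-(triisopropylsilyloxy)phenyl]prop-1-en-1-one (ketene) | COc1cc([C@@H](OC/C(O[Si](C)(C)C(C)(C)C)=C/c2cc(OC)c(O[Si](C(C)C)(C(C)C)C(C)C)c(OC)c2)C=C=O)ccc1O[Si](C(C)C)(C(C)C)C(C)C | intermediate (not isolated)
17 | (1R,2S,5S,6R)-cyclobutanone (labels of the overview): cis-fused 3-oxabicyclo[3.2.0]heptanone, TIPS-guaiacyl at C2, OTBS at C5, TIPS-syringyl at C6, C8=O | COc1cc([C@H]2OC[C@]3(O[Si](C)(C)C(C)(C)C)[C@@H](c4cc(OC)c(O[Si](C(C)C)(C(C)C)C(C)C)c(OC)c4)C(=O)[C@H]23)ccc1O[Si](C(C)C)(C(C)C)C(C)C | intermediate (key-step product)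
18 | (1R,2S,5S,6R)-5-(tert-butyldimethylsilyloxy)-6-[3,5-dimethoxy-4-(triisopropylsilyloxy)phenyl]-2-[3-methoxy-4-(triisopropylsilyloxy)phenyl]-3,7-dioxabicyclo[3.3.0]octan-8-one | COc1cc([C@H]2OC[C@]3(O[Si](C)(C)C(C)(C)C)[C@@H](c4cc(OC)c(O[Si](C(C)C)(C(C)C)C(C)C)c(OC)c4)OC(=O)[C@H]23)ccc1O[Si](C(C)C)(C(C)C)C(C)C | intermediate
19 | lactol of 18 (3,7-dioxabicyclo[3.3.0]octan-8-ol, C8 epimers) | COc1cc([C@H]2OC[C@]3(O[Si](C)(C)C(C)(C)C)[C@@H](c4cc(OC)c(O[Si](C(C)C)(C(C)C)C(C)C)c(OC)c4)OC(O)[C@H]23)ccc1O[Si](C(C)C)(C(C)C)C(C)C | intermediate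
20 | (1R,2S,5S,6R)-5-(tert-butyldimethylsilyloxy)-6-[3,5-dimethoxy-4-(triisopropylsilyloxy)phenyl]-2-[3-methoxy-4-(triisopropylsilyloxy)phenyl]-3,7-dioxabicyclo[3.3.0]octane | COc1cc([C@H]2OC[C@]3(O[Si](C)(C)C(C)(C)C)[C@@H](c4cc(OC)c(O[Si](C(C)C)(C(C)C)C(C)C)c(OC)c4)OC[C@H]23)ccc1O[Si](C(C)C)(C(C)C)C(C)C | intermediate
21 | fraxiresinol, (1R,2S,5S,6R)-6-(4-hydroxy-3,5-dimethoxyphenyl)-2-(4-hydroxy-3-methoxyphenyl)-3,7-dioxabicyclo[3.3.0]octan-5-ol | COc1cc([C@H]2OC[C@]3(O)[C@@H](c4cc(OC)c(O)c(OC)c4)OC[C@H]23)ccc1O | target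

**Step count**

Total steps: 13. Longest linear sequence: 11 steps (steps 1, 2, 5–13; the branch through steps 3 and 4 is of equal length).

**Steps most likely to fail**

Step 9. The light-driven sequence may be diverted before the cycloaddition: the Z enol ether may isomerise by energy transfer, the excited diazoketone may react as a carbene with the enol ether (cyclopropanation) instead of undergoing the 1,2-shift, and the ketene may be intercepted before it reaches the alkene; insufficient face discrimination by the C2 group would add a diastereomer problem. The fallback makes the same ketene without light by base-induced elimination. It sets out from 15: Arndt–Eistert homologation in the dark (AgOCOPh cat., Et3N, THF/H2O, 20 °C) should give (3S)-3-{[(2Z)-2-(tert-butyldimethylsilyloxy)-3-[3,5-dimethoxy-4-(triisopropylsilyloxy)phenyl]prop-2-en-1-yl]oxy}-3-[3-methoxy-4-(triisopropylsilyloxy)phenyl]propanoic acid F1. Treatment with 1-chloro-N,N,2-trimethylprop-1-en-1-amine (CH2Cl2, 0 °C, neutral) should give the corresponding acid chloride F2. Slow addition of F2 to Et3N in PhMe at 100 °C should dehydrochlorinate it to ketene 16 at low stationary concentration, and the thermal intramolecular [2+2] cycloaddition then returns to the route at 17.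

Step 5. Enantiofacial control in the proton transfer that sets C2 may be insufficient, because the α-hydroxy ketone can chelate the iron centre and open an unselective background path; ylide formation at the ketone carbonyl is a further drain. The fallback sets the stereocenter by resolution and sets out from 3 and 9. Insertion with Rh2(OAc)4 (1 mol%, CH2Cl2, 20 °C) should give the racemic keto ester methyl 2-{3-[3,5-dimethoxy-4-(triisopropylsilyloxy)phenyl]-2-oxopropoxy}-2-[3-methoxy-4-(triisopropylsilyloxy)phenyl]acetate F3. Me3SnOH (ClCH2CH2Cl, 70 °C) should give the racemic keto acid F4. Salt formation with 1-phenylethylamine gives the (R)-acid 1-phenylethylammonium salt F5, which is to be purified by fractional crystallisation; the amine enantiomer is chosen by trial so that the salt of the (R)-acid is the less soluble one. Liberation with dilute HCl returns to the route at 11.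

Step 7. Under the silyl triflate and amine the transient silyl ester may be enolised to a silyl ketene acetal, eroding the configuration at C2. Z selectivity may be incomplete. The free carboxylic acid may protodesilylate the enol ether during isolation. The fallback installs the enol ether before the carboxyl group is unmasked and sets out from 10. TBSOTf and Et3N (CH2Cl2, −78 → 0 °C) should give methyl (2R)-2-{[(2Z)-2-(tert-butyldimethylsilyloxy)-3-[3,5-dimethoxy-4-(triisopropylsilyloxy)phenyl]prop-2-en-1-yl]oxy}-2-[3-methoxy-4-(triisopropylsilyloxy)phenyl]acetate F6, a neutral compound on which the Z and E isomers can be separated. Me3SnOH (ClCH2CH2Cl, 70 °C, buffered work-up) then cleaves the methyl ester and returns to the route at 13, which is taken on at once.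

**Further compounds**

F1 | step 9 | (3S)-3-{[(2Z)-2-(tert-butyldimethylsilyloxy)-3-[3,5-dimethoxy-4-(triisopropylsilyloxy)phenyl]prop-2-en-1-yl]oxy}-3-[3-methoxy-4-(triisopropylsilyloxy)phenyl]propanoic acid | COc1cc([C@@H](OC/C(O[Si](C)(C)C(C)(C)C)=C/c2cc(OC)c(O[Si](C(C)C)(C(C)C)C(C)C)c(OC)c2)CC(=O)O)ccc1O[Si](C(C)C)(C(C)C)C(C)C
F2 | step 9 | (3S)-3-{[(2Z)-2-(tert-butyldimethylsilyloxy)-3-[3,5-dimethoxy-4-(triisopropylsilyloxy)phenyl]prop-2-en-1-yl]oxy}-3-[3-methoxy-4-(triisopropylsilyloxy)phenyl]propanoyl chloride | COc1cc([C@@H](OC/C(O[Si](C)(C)C(C)(C)C)=C/c2cc(OC)c(O[Si](C(C)C)(C(C)C)C(C)C)c(OC)c2)CC(=O)Cl)ccc1O[Si](C(C)C)(C(C)C)C(C)C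
F3 | step 5 | racemic methyl 2-{3-[3,5-dimethoxy-4-(triisopropylsilyloxy)phenyl]-2-oxopropoxy}-2-[3-methoxy-4-(triisopropylsilyloxy)phenyl]acetate | COc1cc(C(OCC(=O)Cc2cc(OC)c(O[Si](C(C)C)(C(C)C)C(C)C)c(OC)c2)C(=O)OC)ccc1O[Si](C(C)C)(C(C)C)C(C)C
F4 | step 5 | racemic 2-{3-[3,5-dimethoxy-4-(triisopropylsilyloxy)phenyl]-2-oxopropoxy}-2-[3-methoxy-4-(triisopropylsilyloxy)phenyl]acetic acid | COc1cc(C(OCC(=O)Cc2cc(OC)c(O[Si](C(C)C)(C(C)C)C(C)C)c(OC)c2)C(=O)O)ccc1O[Si](C(C)C)(C(C)C)C(C)C
F5 | step 5 | 1-phenylethylammonium salt of (2R)-acid 11 (hand of the amine not drawn) | COc1cc([C@@H](OCC(=O)Cc2cc(OC)c(O[Si](C(C)C)(C(C)C)C(C)C)c(OC)c2)C(=O)[O-])ccc1O[Si](C(C)C)(C(C)C)C(C)C.CC([NH3+])c1ccccc1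
F6 | step 7 | methyl (2R)-2-{[(2Z)-2-(tert-butyldimethylsilyloxy)-3-[3,5-dimethoxy-4-(triisopropylsilyloxy)phenyl]prop-2-en-1-yl]oxy}-2-[3-methoxy-4-(triisopropylsilyloxy)phenyl]acetate | COc1cc([C@@H](OC/C(O[Si](C)(C)C(C)(C)C)=C/c2cc(OC)c(O[Si](C(C)C)(C(C)C)C(C)C)c(OC)c2)C(=O)OC)ccc1O[Si](C(C)C)(C(C)C)C(C)C
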